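The flavanone is disconnected at C4–C4a and C8a–O1. Because C4a and C8a are adjacent carbons of ring A that carry the C4 ketone and the ring C oxygen O1, an aryne spanning these two atoms can be inserted into the C–O bond of a carboxylic acid. In one operation the carboxylate oxygen becomes the C8a phenol and the acyl carbon is delivered to C4a, while O5 and O7 stay masked. The aryne precursor is a 2-silylaryl triflate made from a symmetric prenylated phenol; the acid is a (3R)-3-aryl-3-silyloxypropanoic acid from asymmetric hydrogenation. Desilylation, Mitsunobu closure with inversion and acidic unmasking then give the (2S) target.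

Key step: step 12

Remark (assumption): the (S)-BINAP ruthenium catalyst is taken to reduce the aryl keto ester with the same facial sense as simple beta-keto esters; this corresponds to the (3R) alcohol because the aryl group outranks the CH2CO2Et arm.

Step 1
Reactants: 1 phloroglucinol
Product: 2 5-(triisopropylsilyloxy)benzene-1,3-diol
Conditions: 1 (3 equiv), TIPSCl (1 equiv), imidazole, DMF, 0 °C to rt
Reagents that add atoms: triisopropylsilyl chloride, CC(C)[Si](Cl)(C(C)C)C(C)C
Why: Silylation of a phenol with a bulky silyl chloride and imidazole; the threefold excess of the cheap triol should hold the reaction at the mono-ether, and unreacted triol is washed out with water.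

Step 2
Reactants: 2 5-(triisopropylsilyloxy)benzene-1,3-diol
Product: 3 [3,5-bis(methoxymethoxy)phenoxy]triisopropylsilane
Conditions: MOMCl (2.5 equiv), EtN(iPr)2, CH2Cl2, 0 °C to rt
Reagents that add atoms: chloromethyl methyl ether, COCCl
Why: O-Alkylation of the two remaining phenols with the reactive alpha-chloro ether under amine base, conditions to which the aryl silyl ether is inert.

Step 3
Reactants: 3 [3,5-bis(methoxymethoxy)phenoxy]triisopropylsilane; 4 prenyl bromide
Product: 6 [3,5-bis(methoxymethoxy)-4-(3-methylbut-2-en-1-yl)phenoxy]triisopropylsilane, via aryllithium 5 (not isolated)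
Conditions: n-BuLi, THF, 0 °C; CuI (0.2 equiv), then 4, −78 °C to rt
Reagents that add atoms: none
Why: Directed ortho-metalation removes the one proton flanked by both methoxymethoxy groups (the positions beside the bulky silyl ether are only singly activated and shielded), and the aryllithium is then allylated at the primary carbon of 4 under copper catalysis.

Step 4
Reactants: 6 [3,5-bis(methoxymethoxy)-4-(3-methylbut-2-en-1-yl)phenoxy]triisopropylsilane
Product: 7 3,5-bis(methoxymethoxy)-4-(3-methylbut-2-en-1-yl)phenol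
Conditions: Bu4NF, THF, 0 °C
Reagents that add atoms: none
Why: Fluoride-induced cleavage of the aryl silyl ether, which leaves the acetal ethers and the alkene untouched.

Step 5
Reactants: 7 3,5-bis(methoxymethoxy)-4-(3-methylbut-2-en-1-yl)phenol
Product: 8 2-bromo-3,5-bis(methoxymethoxy)-4-(3-methylbut-2-en-1-yl)phenol
Conditions: NBS (1.0 equiv), CH2Cl2, −78 °C
Reagents that add atoms: N-bromosuccinimide, O=C1CCC(=O)N1Br
Why: Electrophilic aromatic bromination ortho to the free hydroxyl; the two open ring positions are equivalent by symmetry, and the trioxygenated ring should outpace the trisubstituted alkene at low temperature with one equivalent of NBS.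

Step 6
Reactants: 8 2-bromo-3,5-bis(methoxymethoxy)-4-(3-methylbut-2-en-1-yl)phenol
Product: 11 3,5-bis(methoxymethoxy)-4-(3-methylbut-2-en-1-yl)-2-(trimethylsilyl)phenyl trifluoromethanesulfonate, via aryl trimethylsilyl ether 9 (not isolated), via lithium silylphenoxide 10 (not isolated)
Conditions: HMDS, THF, reflux, then evaporation; n-BuLi, THF, −100 to −78 °C; Tf2O, −100 to −78 °C
Reagents that add atoms: hexamethyldisilazane, C[Si](C)(C)N[Si](C)(C)C; trifluoromethanesulfonic anhydride, O=S(=O)(OS(=O)(=O)C(F)(F)F)C(F)(F)F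
Why: O-Silylation, bromine–lithium exchange and a retro-Brook 1,3-shift of silicon from oxygen to carbon give the ortho-silyl phenoxide, which is triflated in the same flask, the standard entry to ortho-silylaryl triflates.

Step 7
Reactants: 12 acetovanillone
Product: 13 1-[3-methoxy-4-(methoxymethoxy)phenyl]ethan-1-one
Conditions: MOMCl, EtN(iPr)2, CH2Cl2, 0 °C to rt
Reagents that add atoms: chloromethyl methyl ether, COCCl
Why: O-Alkylation of the acidic para-acyl phenol with the alpha-chloro ether under amine base.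

Step 8
Reactants: 13 1-[3-methoxy-4-(methoxymethoxy)phenyl]ethan-1-one; 14 diethyl carbonate
Product: 15 ethyl 3-[3-methoxy-4-(methoxymethoxy)phenyl]-3-oxopropanoate
Conditions: NaH (2.5 equiv), 14 (3 equiv), toluene, 80 °C; AcOH quench
Reagents that add atoms: none
Why: Crossed Claisen condensation of the methyl ketone enolate with the non-enolisable carbonate, driven by deprotonation of the beta-keto ester that forms.

Step 9
Reactants: 15 ethyl 3-[3-methoxy-4-(methoxymethoxy)phenyl]-3-oxopropanoate
Product: 16 ethyl (3R)-3-hydroxy-3-[3-methoxy-4-(methoxymethoxy)phenyl]propanoate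
Conditions: H2 (50 atm), RuCl2[(S)-BINAP] (0.5 mol %), EtOH, 50 °C
Reagents that add atoms: none
Why: Noyori asymmetric hydrogenation of a beta-keto ester through the ester-chelated ruthenium hydride; the (S)-ligand should deliver hydrogen to the face that gives the (3R) alcohol.

Step 10
Reactants: 16 ethyl (3R)-3-hydroxy-3-[3-methoxy-4-(methoxymethoxy)phenyl]propanoate
Product: 17 ethyl (3R)-3-[3-methoxy-4-(methoxymethoxy)phenyl]-3-(triisopropylsilyloxy)propanoate
Conditions: TIPSOTf, 2,6-lutidine, CH2Cl2, −78 to 0 °C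
Reagents that add atoms: triisopropylsilyl trifluoromethanesulfonate, CC(C)[Si](OS(=O)(=O)C(F)(F)F)(C(C)C)C(C)C
Why: Silylation of the secondary benzylic alcohol with a silyl triflate and a hindered pyridine base, which does not touch the stereocentre.

Step 11
Reactants: 17 ethyl (3R)-3-[3-methoxy-4-(methoxymethoxy)phenyl]-3-(triisopropylsilyloxy)propanoate
Product: 18 (3R)-3-[3-methoxy-4-(methoxymethoxy)phenyl]-3-(triisopropylsilyloxy)propanoic acid
Conditions: LiOH·H2O, THF/EtOH/H2O, rt; then 0.5 M HCl to pH 4, 0 °C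
Reagents that add atoms: lithium hydroxide, [Li+].[OH-]
Why: Saponification of the ethyl ester; the silyl ether and the acetal survive the base and the brief, mild acidification.

Step 12
Reactants: 11 3,5-bis(methoxymethoxy)-4-(3-methylbut-2-en-1-yl)-2-(trimethylsilyl)phenyl trifluoromethanesulfonate; 18 (3R)-3-[3-methoxy-4-(methoxymethoxy)phenyl]-3-(triisopropylsilyloxy)propanoic acid
Product: 21 (3R)-1-[6-hydroxy-2,4-bis(methoxymethoxy)-3-(3-methylbut-2-en-1-yl)phenyl]-3-[3-methoxy-4-(methoxymethoxy)phenyl]-3-(triisopropylsilyloxy)propan-1-one, via potassium carboxylate 19 (not isolated), via aryne 20 (not isolated)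
Conditions: 18 (1.2 equiv), KH (1.2 equiv), THF, 0 °C; then KF, 18-crown-6, 11 (1.0 equiv, slow addition), THF, rt to 40 °C; AcOH quench
Reagents that add atoms: none
Why: Fluoride strips the trimethylsilyl group of 11 and triflate leaves to give aryne 20; the crown-solvated carboxylate 19 adds through oxygen to C8a, and the resulting C4a aryl anion attacks the neighbouring ester carbonyl to form a transient four-membered benzoxete alkoxide that opens to the ortho-acyl phenoxide, so the C8a–O and C4–C4a bonds arise in one sequence. The closest known reaction type is the fluoride-induced insertion of arynes into the C–O bond of carboxylic acids, which gives ortho-hydroxyaryl ketones. No ring is kept: the only closure is the transient 4-exo-trig attack on the carbonyl, which is undone by ring opening. No stereocentre is formed, and C3 of the acid is neither deprotonated nor ionised under these aprotic conditions. The step needs regioselective addition to the unsymmetrical aryne, which the inductive pull of the C5 methoxymethoxy group next to C4a should secure by stabilising negative charge there and steering the oxygen to the distal carbon C8a. It also needs acyl transfer to beat protonation and silanolate loss, which the pre-formed potassium salt, the absence of proton donors, the robust triisopropylsilyl ether and the mild temperature are meant to ensure.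

Step 13
Reactants: 21 (3R)-1-[6-hydroxy-2,4-bis(methoxymethoxy)-3-(3-methylbut-2-en-1-yl)phenyl]-3-[3-methoxy-4-(methoxymethoxy)phenyl]-3-(triisopropylsilyloxy)propan-1-one
Product: 22 (3R)-3-hydroxy-1-[6-hydroxy-2,4-bis(methoxymethoxy)-3-(3-methylbut-2-en-1-yl)phenyl]-3-[3-methoxy-4-(methoxymethoxy)phenyl]propan-1-one
Conditions: HF·pyridine, excess pyridine, THF, 0 °C to rt
Reagents that add atoms: none
Why: Fluoride-mediated cleavage of the secondary silyl ether under buffered, weakly acidic conditions, which avoid base-induced retro-aldol cleavage or elimination of the beta-hydroxy ketone and leave the acetals intact.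

Step 14
Reactants: 22 (3R)-3-hydroxy-1-[6-hydroxy-2,4-bis(methoxymethoxy)-3-(3-methylbut-2-en-1-yl)phenyl]-3-[3-methoxy-4-(methoxymethoxy)phenyl]propan-1-one
Product: 23 (2S)-2-[3-methoxy-4-(methoxymethoxy)phenyl]-5,7-bis(methoxymethoxy)-6-(3-methylbut-2-en-1-yl)chroman-4-one
Conditions: PPh3, DIAD, toluene, 0 °C
Reagents that add atoms: none
Why: Intramolecular Mitsunobu etherification: the only free phenol (at C8a) displaces the activated benzylic oxygen in a 6-exo-tet SN2 closure of ring C, so the (3R) carbinol is inverted to the (2S) centre, and with O5 still protected no 8-prenyl isomer can form.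

Step 15
Reactants: 23 (2S)-2-[3-methoxy-4-(methoxymethoxy)phenyl]-5,7-bis(methoxymethoxy)-6-(3-methylbut-2-en-1-yl)chroman-4-one
Product: 24 (2S)-5,7-dihydroxy-2-(4-hydroxy-3-methoxyphenyl)-6-(3-methylbut-2-en-1-yl)chroman-4-one
Conditions: 3 M HCl (aq), MeOH, 40 °C
Reagents that add atoms: none
Why: Acid-catalysed acetal cleavage (transacetalisation to methanol) frees the three phenols; the C2 centre is not labile under dilute acid, in contrast to base, and short exposure should spare the prenyl group.

Compound list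
1 | phloroglucinol (benzene-1,3,5-triol) | Oc1cc(O)cc(O)c1 | starting material
2 | 5-(triisopropylsilyloxy)benzene-1,3-diol | CC(C)[Si](Oc1cc(O)cc(O)c1)(C(C)C)C(C)C | intermediate
3 | [3,5-bis(methoxymethoxy)phenoxy]triisopropylsilane | COCOc1cc(OCOC)cc(O[Si](C(C)C)(C(C)C)C(C)C)c1 | intermediate
4 | prenyl bromide (1-bromo-3-methylbut-2-ene) | CC(C)=CCBr | starting material
5 | [2,6-bis(methoxymethoxy)-4-(triisopropylsilyloxy)phenyl]lithium | [Li]c1c(OCOC)cc(O[Si](C(C)C)(C(C)C)C(C)C)cc1OCOC | intermediate (not isolated)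
6 | [3,5-bis(methoxymethoxy)-4-(3-methylbut-2-en-1-yl)phenoxy]triisopropylsilane | CC(C)=CCc1c(OCOC)cc(O[Si](C(C)C)(C(C)C)C(C)C)cc1OCOC | intermediate
7 | 3,5-bis(methoxymethoxy)-4-(3-methylbut-2-en-1-yl)phenol | CC(C)=CCc1c(OCOC)cc(O)cc1OCOC | intermediate
8 | 2-bromo-3,5-bis(methoxymethoxy)-4-(3-methylbut-2-en-1-yl)phenol | CC(C)=CCc1c(OCOC)cc(O)c(Br)c1OCOC | intermediate
9 | [2-bromo-3,5-bis(methoxymethoxy)-4-(3-methylbut-2-en-1-yl)phenoxy]trimethylsilane | C[Si](C)(C)Oc1cc(OCOC)c(CC=C(C)C)c(OCOC)c1Br | intermediate (not isolated)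
10 | lithium 3,5-bis(methoxymethoxy)-4-(3-methylbut-2-en-1-yl)-2-(trimethylsilyl)phenolate | [Li+].[O-]c1cc(OCOC)c(CC=C(C)C)c(OCOC)c1[Si](C)(C)C | intermediate (not isolated)
11 | 3,5-bis(methoxymethoxy)-4-(3-methylbut-2-en-1-yl)-2-(trimethylsilyl)phenyl trifluoromethanesulfonate | C[Si](C)(C)c1c(OS(=O)(=O)C(F)(F)F)cc(OCOC)c(CC=C(C)C)c1OCOC | intermediate
12 | acetovanillone (1-(4-hydroxy-3-methoxyphenyl)ethan-1-one) | CC(=O)c1ccc(O)c(OC)c1 | starting material
13 | 1-[3-methoxy-4-(methoxymethoxy)phenyl]ethan-1-one | CC(=O)c1ccc(OCOC)c(OC)c1 | intermediate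
14 | diethyl carbonate | CCOC(=O)OCC | starting material
15 | ethyl 3-[3-methoxy-4-(methoxymethoxy)phenyl]-3-oxopropanoate | CCOC(=O)CC(=O)c1ccc(OCOC)c(OC)c1 | intermediate
16 | ethyl (3R)-3-hydroxy-3-[3-methoxy-4-(methoxymethoxy)phenyl]propanoate | CCOC(=O)C[C@@H](O)c1ccc(OCOC)c(OC)c1 | intermediate
17 | ethyl (3R)-3-[3-methoxy-4-(methoxymethoxy)phenyl]-3-(triisopropylsilyloxy)propanoate | CCOC(=O)C[C@@H](O[Si](C(C)C)(C(C)C)C(C)C)c1ccc(OCOC)c(OC)c1 | intermediate
18 | (3R)-3-[3-methoxy-4-(methoxymethoxy)phenyl]-3-(triisopropylsilyloxy)propanoic acid | OC(=O)C[C@@H](O[Si](C(C)C)(C(C)C)C(C)C)c1ccc(OCOC)c(OC)c1 | intermediate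
19 | potassium (3R)-3-[3-methoxy-4-(methoxymethoxy)phenyl]-3-(triisopropylsilyloxy)propanoate | [K+].[O-]C(=O)C[C@@H](O[Si](C(C)C)(C(C)C)C(C)C)c1ccc(OCOC)c(OC)c1 | intermediate (not isolated)
20 | 3,5-bis(methoxymethoxy)-4-(3-methylbut-2-en-1-yl)benzyne (1,2-didehydrobenzene) | C1#CC(OCOC)=C(CC=C(C)C)C(OCOC)=C1 | intermediate (not isolated)
21 | (3R)-1-[6-hydroxy-2,4-bis(methoxymethoxy)-3-(3-methylbut-2-en-1-yl)phenyl]-3-[3-methoxy-4-(methoxymethoxy)phenyl]-3-(triisopropylsilyloxy)propan-1-one | CC(C)[Si](C(C)C)(C(C)C)O[C@H](CC(=O)c1c(O)cc(OCOC)c(CC=C(C)C)c1OCOC)c1ccc(OCOC)c(OC)c1 | intermediate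
22 | (3R)-3-hydroxy-1-[6-hydroxy-2,4-bis(methoxymethoxy)-3-(3-methylbut-2-en-1-yl)phenyl]-3-[3-methoxy-4-(methoxymethoxy)phenyl]propan-1-one | O[C@H](CC(=O)c1c(O)cc(OCOC)c(CC=C(C)C)c1OCOC)c1ccc(OCOC)c(OC)c1 | intermediate
23 | (2S)-2-[3-methoxy-4-(methoxymethoxy)phenyl]-5,7-bis(methoxymethoxy)-6-(3-methylbut-2-en-1-yl)chroman-4-one | COc1cc([C@@H]2CC(=O)c3c(cc(OCOC)c(CC=C(C)C)c3OCOC)O2)ccc1OCOC | intermediate
24 | (2S)-5,7-dihydroxy-2-(4-hydroxy-3-methoxyphenyl)-6-(3-methylbut-2-en-1-yl)chroman-4-one | COc1cc([C@@H]2CC(=O)c3c(cc(O)c(CC=C(C)C)c3O)O2)ccc1O | target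

Total step count: 15. Longest linear sequence: 10 steps (steps 1 to 6, then 12 to 15).

Steps most likely to fail

1. Step 12. The C4a aryl anion may be protonated before the acyl shift, so that only O-arylation occurs. It may also abstract an alpha-proton of its own ester arm, after which silanolate is lost, or the product phenoxide may be arylated a second time. The fallback sets out from bromophenol 8 and acid 18 and rejoins the route at 21. Carbodiimide esterification (EDC, DMAP, CH2Cl2) should give the aryl ester 2-bromo-3,5-bis(methoxymethoxy)-4-(3-methylbut-2-en-1-yl)phenyl (3R)-3-[3-methoxy-4-(methoxymethoxy)phenyl]-3-(triisopropylsilyloxy)propanoate F1. Bromine–lithium exchange (n-BuLi, THF, −100 °C) then places the carbanion at the same C4a position and triggers an anionic Fries-type 1,3-shift of the acyl group from oxygen to carbon. Aqueous work-up should deliver 21, with the C8a oxygen now coming from the phenol.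

2. Step 14. The electron-rich benzylic oxyphosphonium may ionise in part before the phenol attacks, which would erode the configuration at C2, or it may lose water to the enone. The fallback sets out from 22 and rejoins at 23, and sets C2 by kinetic resolution instead of by displacement. Base-induced dehydration (KOH, EtOH, rt) should give the chalcone (E)-1-[6-hydroxy-2,4-bis(methoxymethoxy)-3-(3-methylbut-2-en-1-yl)phenyl]-3-[3-methoxy-4-(methoxymethoxy)phenyl]prop-2-en-1-one F2. Oxa-Michael closure (NaOAc, EtOH, reflux) then gives racemic 2-[3-methoxy-4-(methoxymethoxy)phenyl]-5,7-bis(methoxymethoxy)-6-(3-methylbut-2-en-1-yl)chroman-4-one F3. Asymmetric transfer hydrogenation with Cp*RhCl[(R,R)-TsDPEN] (HCO2H/Et3N, EtOAc, rt, stopped near half conversion) should reduce only the (2R) enantiomer, to the cis alcohol (2R,4R)-2-[3-methoxy-4-(methoxymethoxy)phenyl]-5,7-bis(methoxymethoxy)-6-(3-methylbut-2-en-1-yl)chroman-4-ol F4. The unreduced (2S) ketone 23 is separated by chromatography. At most half of the material is recovered this way.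

3. Step 5. The bromonium source may attack the prenyl double bond, or the ring may be brominated twice. The fallback sets out from phenol 7 and rejoins at 11, replacing steps 5 and 6 by carbamate-directed silylation. Isopropyl isocyanate with Et3N in CH2Cl2 should give 3,5-bis(methoxymethoxy)-4-(3-methylbut-2-en-1-yl)phenyl N-isopropylcarbamate F5. In-situ N-silylation (TMSOTf, TMEDA), ortho-lithiation (n-BuLi, TMEDA, Et2O, −78 °C) and a TMSCl quench should give 3,5-bis(methoxymethoxy)-4-(3-methylbut-2-en-1-yl)-2-(trimethylsilyl)phenyl N-isopropylcarbamate F6. Carbamate cleavage (DBU, Et2NH, MeCN, 40 °C) followed by PhNTf2 in the same flask should give triflate 11.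

Further compounds
F1 | step 12 | 2-bromo-3,5-bis(methoxymethoxy)-4-(3-methylbut-2-en-1-yl)phenyl (3R)-3-[3-methoxy-4-(methoxymethoxy)phenyl]-3-(triisopropylsilyloxy)propanoate | CC(C)=CCc1c(OCOC)cc(OC(=O)C[C@@H](O[Si](C(C)C)(C(C)C)C(C)C)c2ccc(OCOC)c(OC)c2)c(Br)c1OCOC
F2 | step 14 | (E)-1-[6-hydroxy-2,4-bis(methoxymethoxy)-3-(3-methylbut-2-en-1-yl)phenyl]-3-[3-methoxy-4-(methoxymethoxy)phenyl]prop-2-en-1-one | COCOc1ccc(/C=C/C(=O)c2c(O)cc(OCOC)c(CC=C(C)C)c2OCOC)cc1OC
F3 | step 14 | racemic 2-[3-methoxy-4-(methoxymethoxy)phenyl]-5,7-bis(methoxymethoxy)-6-(3-methylbut-2-en-1-yl)chroman-4-one | COc1cc(C2CC(=O)c3c(cc(OCOC)c(CC=C(C)C)c3OCOC)O2)ccc1OCOC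
F4 | step 14 | (2R,4R)-2-[3-methoxy-4-(methoxymethoxy)phenyl]-5,7-bis(methoxymethoxy)-6-(3-methylbut-2-en-1-yl)chroman-4-ol | COc1cc([C@H]2C[C@@H](O)c3c(cc(OCOC)c(CC=C(C)C)c3OCOC)O2)ccc1OCOC
F5 | step 5 | 3,5-bis(methoxymethoxy)-4-(3-methylbut-2-en-1-yl)phenyl N-isopropylcarbamate | CC(C)NC(=O)Oc1cc(OCOC)c(CC=C(C)C)c(OCOC)c1
F6 | step 5 | 3,5-bis(methoxymethoxy)-4-(3-methylbut-2-en-1-yl)-2-(trimethylsilyl)phenyl N-isopropylcarbamate | CC(C)NC(=O)Oc1cc(OCOC)c(CC=C(C)C)c(OCOC)c1[Si](C)(C)C
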